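The route rests on cutting the C7–C1' bond between ring A (the acylated trione, quaternary at C3) and ring B (the cyclopentane). C7 sits on C1, between the C2 and C6 carbonyls, and C2', the neighbour of C1', carries oxygen. C7=C1–C2=O is therefore a latent 1-oxadiene and C1'=C2'–OSi its electron-rich partner. One thermal [4+2] step forges C7–C1' and O–C2', closes a sacrificial dihydropyran and sets C1' trans to C5'. The precursors are the morpholinomethyl Mannich base of the enantiopure ring A trione and the (S)-triethylsilyl enol ether of 3-isopropenylcyclopentanone. Ketal hydrolysis and methyl addition at C2' complete the target.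

Key step: step 9

Atom labels: ring A is C1–C6 (C1 bears C7, C3 is quaternary, C5 bears the acyl group). C7 is the bridging CH2. Ring B is C1'–C5' (C1' bears C7, C2' bears oxygen, C5' bears isopropenyl).

Configuration read from the target SMILES: C3 R, acyl side chain R, C1' R, C2' S, C5' S. On ring B, C7 is trans to the isopropenyl group and cis to the hydroxyl group.

Assumption: ring A compounds are rapidly equilibrating enol tautomers. Each is drawn and named as one tautomer, and the C3 descriptor refers to that drawing.

Step 1
Reactants: 1 cyclopent-2-en-1-one; 2 isopropenylmagnesium bromide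
Product: 4 (S)-triethyl{[3-(prop-1-en-2-yl)cyclopent-1-en-1-yl]oxy}silane, via bromomagnesium enolate 3 (not isolated)
Conditions: CuBr·SMe2 (5 mol %), 1-[2-(diphenylphosphino)ferrocenyl]ethyldicyclohexylphosphine (6 mol %, the antipode that gives the S product), t-BuOMe, −75 °C, slow addition of 2; then Et3SiCl, Et3N, DMPU, −75 °C → rt
Reagents that add atoms: chlorotriethylsilane, CC[Si](Cl)(CC)CC
Why: Copper-catalysed asymmetric conjugate addition of a Grignard reagent sets C5' through ligand-controlled choice of the enone face, O-silylation of the regiodefined enolate fixes the double bond on the substituted side (C1'=C2'), and any minor enantiomer should be shed later as a diastereomer once the enantiopure ring A is attached.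

Step 2
Reactants: 5 dimethyl methylmalonate
Product: 7 dimethyl 2-methyl-2-(3-methylbut-2-en-1-yl)propanedioate, via sodium enolate 6 (not isolated)
Conditions: NaH, THF, 0 °C; then prenyl bromide, 0 °C → rt
Reagents that add atoms: prenyl bromide (1-bromo-3-methylbut-2-ene), CC(C)=CCBr
Why: Malonic ester alkylation (SN2 at a primary allylic bromide) builds the fully substituted carbon that becomes C3, and the product is still prochiral, so no stereocentre is set here.

Step 3
Reactants: 7 dimethyl 2-methyl-2-(3-methylbut-2-en-1-yl)propanedioate
Product: 8 (R)-2-(methoxycarbonyl)-2,5-dimethylhex-4-enoic acid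
Conditions: pig liver esterase, phosphate buffer pH 7.2–DMSO (3:1), rt, pH-stat (1 M NaOH); then cold 1 M HCl to pH 3, EtOAc
Reagents that add atoms: water, O
Why: Enzymatic desymmetrisation of a prochiral α,α-disubstituted dimethyl malonate should cleave the pro-S ester, in line with the enzyme's known preference for methyl/alkyl malonates whose larger substituent has five or more carbons, which creates C3 as the (R)-half-ester, and hydrolysis stops there because the carboxylate is not accepted as a substrate.

Step 4
Reactants: 9 (R)-2-methylbutanoic acid; 10 tert-butyl acetoacetate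
Product: 12 tert-butyl (4R)-2-acetyl-4-methyl-3-oxohexanoate, via (R)-2-methylbutanoyl chloride 11 (not isolated)
Conditions: (COCl)2 (1.05 equiv), DMF (cat.), CH2Cl2, 0 °C → rt, N2 purge; then 10, MgCl2, pyridine, CH2Cl2, 0 °C → rt
Reagents that add atoms: none
Why: C-acylation of a β-keto ester under soft enolisation (MgCl2 and a weak amine base) needs no strong base, so the stereocentre next to the acyl carbon is carried through unchanged.

Step 5
Reactants: 12 tert-butyl (4R)-2-acetyl-4-methyl-3-oxohexanoate
Product: 13 (R)-5-methylheptane-2,4-dione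
Conditions: TFA–CH2Cl2 (1:4), rt
Reagents that add atoms: none
Why: Acidolysis of the tert-butyl ester followed by spontaneous decarboxylation of the β-keto acid releases the unsymmetrical β-diketone, which enolises at its central carbon and not towards the stereocentre.

Step 6
Reactants: 8 (R)-2-(methoxycarbonyl)-2,5-dimethylhex-4-enoic acid; 13 (R)-5-methylheptane-2,4-dione
Product: 16 methyl (2R,8R)-2,8-dimethyl-2-(3-methylbut-2-en-1-yl)-3,5,7-trioxodecanoate, via half-ester acid chloride 14 (not isolated), via dilithium dienediolate 15 (not isolated)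
Conditions: 8, 1-chloro-N,N,2-trimethylprop-1-en-1-amine, THF, 0 °C → rt (gives 14); 13 (2 equiv), LDA (4.1 equiv), THF, −78 → 0 °C (gives 15); 14 added to 15, −78 °C; aq NH4Cl; surplus 13 recovered
Reagents that add atoms: none
Why: In this Claisen-type γ-acylation of a β-diketone 1,3-dianion the second deprotonation occurs at the methyl terminus and not at the methine, so the side-chain centre is untouched, the terminal carbanion attacks only the acid chloride (formed under neutral conditions and lacking α-hydrogens) and not the hindered methyl ester, so the two malonyl carbonyls stay differentiated and C3 keeps its configuration, and the second equivalent of 15 absorbs the acidic proton of the product.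

Step 7
Reactants: 16 methyl (2R,8R)-2,8-dimethyl-2-(3-methylbut-2-en-1-yl)-3,5,7-trioxodecanoate
Product: 17 (6R)-3,5-dihydroxy-6-methyl-6-(3-methylbut-2-en-1-yl)-2-[(2R)-2-methylbutanoyl]cyclohexa-2,4-dien-1-one (ring A acyl trione)
Conditions: NaOMe (3 equiv), MeOH, 65 °C; cold 1 M HCl to pH 3
Reagents that add atoms: none
Why: In this Dieckmann-type intramolecular Claisen condensation the carbon between the two outer ketones (C5) attacks the ester in a 6-exo-trig closure, the competing aldol path is blocked by the quaternary carbon, any lactone from O-attack is reopened by methoxide so that material drains to the strongly stabilised β-triketonate, and C3 has no way to epimerise.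

Step 8
Reactants: 17 ring A acyl trione
Product: 18 (6R)-3,5-dihydroxy-6-methyl-6-(3-methylbut-2-en-1-yl)-2-[(2R)-2-methylbutanoyl]-4-(morpholin-4-ylmethyl)cyclohexa-2,4-dien-1-one (Mannich base)
Conditions: morpholine and 37% aq CH2O (1.2 equiv each, premixed), EtOH, 0 °C → rt
Reagents that add atoms: formaldehyde, C=O; morpholine, C1COCCN1
Why: In this Mannich reaction C1 is the only unsubstituted nucleophilic carbon of ring A, and the product should separate as its inner salt, which holds back the follow-up reaction to a methylene-bridged dimer and masks the acidic enol for the next step, while no stereocentre is formed.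

Step 9
Reactants: 18 Mannich base; 4 (S)-triethyl{[3-(prop-1-en-2-yl)cyclopent-1-en-1-yl]oxy}silane
Product: 20 (1S,3aR,5R,9aR)-8-hydroxy-5-methyl-5-(3-methylbut-2-en-1-yl)-7-[(2R)-2-methylbutanoyl]-1-(prop-1-en-2-yl)-3a-[(triethylsilyl)oxy]-1,2,3,3a,9,9a-hexahydrocyclopenta[b]chromen-6(5H)-one (cis-fused silyl ketal), via 2-methylene trione 19 (not isolated)
Conditions: 4 (3 equiv), PhMe, 4 Å MS, 110 °C, slow addition of 18 in 1,4-dioxane
Reagents that add atoms: none
Why: Heat expels morpholine from the inner salt 18 (retro-Michael elimination), and the resulting 2-methylene trione 19, an electron-poor 1-oxadiene C7=C1–C2=O, is intercepted by the electron-rich C1'=C2' bond of 4 in a concerted but strongly asynchronous inverse-electron-demand [4+2] cycloaddition in which C7–C1' bonding runs ahead of O–C2' bonding. The closest known reaction type is the oxa-Diels–Alder trapping of 2-alkylidene-1,3-dicarbonyl compounds and ortho-quinone methides, released from Mannich bases or by Knoevenagel condensation, with alkyl and silyl enol ethers. The one new ring, the dihydropyran O–C2=C1–C7–C1'–C2', closes by an intermolecular cycloaddition that is suprafacial on the ring alkene, so O and C7 end up cis and the 6-5 fusion is cis. C1' (R) is controlled by the C5' stereocentre of 4, because the heterodiene approaches the cyclopentene face opposite the isopropenyl group and so places C7 trans to it, and C2' (R in the ketal) follows from C1' through the suprafacial addition; C7 is unsubstituted, so endo/exo orientation creates no further centre. The step needs regio-, chemo- and facial selectivity: the polarisation of the enol ether sends its nucleophilic carbon C1' to the electrophilic terminus C7, its high-lying HOMO makes it far more reactive than the isopropenyl and prenyl alkenes, and an excess of 4 with slow feeding of 18 keeps self-condensation of 19 down. Closure through the C6 oxygen instead of the C2 oxygen, or a stepwise Mukaiyama–Michael course with silyl transfer, would do no harm, since all such products give ketone 21 in step 10.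

Step 10
Reactants: 20 cis-fused silyl ketal
Product: 21 (6R)-3,5-dihydroxy-6-methyl-6-(3-methylbut-2-en-1-yl)-2-[(2R)-2-methylbutanoyl]-4-{[(1R,5S)-2-oxo-5-(prop-1-en-2-yl)cyclopentyl]methyl}cyclohexa-2,4-dien-1-one (2,3-trans cyclopentanone)
Conditions: AcOH–THF–H2O (3:1:1), rt
Reagents that add atoms: none
Why: In this mild acid hydrolysis of a mixed silyl ketal the second oxygen is a vinylogous carboxylate leaving group, so the C2'–O(pyran) bond ionises readily and the silyl group is lost to water, the weak acid leaves the prenyl and isopropenyl groups alone, and C1' cannot be degraded because the trans ketone is also the thermodynamic epimer.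

Step 11
Reactants: 21 2,3-trans cyclopentanone
Product: 22 (6R)-3,5-dihydroxy-4-{[(1R,2S,5S)-2-hydroxy-2-methyl-5-(prop-1-en-2-yl)cyclopentyl]methyl}-6-methyl-6-(3-methylbut-2-en-1-yl)-2-[(2R)-2-methylbutanoyl]cyclohexa-2,4-dien-1-one (target)
Conditions: CeCl3 (anhydrous, 6 equiv), MeMgBr (6 equiv), THF, −78 °C, 1 h; add 21, −78 → 0 °C; aq NH4Cl, then 10% citric acid
Reagents that add atoms: methylmagnesium bromide, C[Mg]Br
Why: In this organocerium 1,2-addition the first two equivalents turn ring A into a dianion in which all four carbonyl groups are enolate-like and inert, the weakly basic reagent adds to the cyclopentanone instead of enolising it, and steric approach control by the adjacent C1' substituent sends methyl to the face anti to C7 (the more distant C5' group has the weaker influence), which leaves the hydroxyl cis to C7 and sets C2' as S.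

Compound list
1 | cyclopent-2-en-1-one | O=C1C=CCC1 | starting material
2 | isopropenylmagnesium bromide | C=C(C)[Mg]Br | starting material
3 | bromomagnesium (S)-3-(prop-1-en-2-yl)cyclopent-1-en-1-olate | C=C(C)[C@H]1CCC(O[Mg]Br)=C1 | intermediate (not isolated)
4 | (S)-triethyl{[3-(prop-1-en-2-yl)cyclopent-1-en-1-yl]oxy}silane | C=C(C)[C@H]1CCC(O[Si](CC)(CC)CC)=C1 | intermediate
5 | dimethyl methylmalonate | COC(=O)C(C)C(=O)OC | starting material
6 | sodium enolate of dimethyl methylmalonate | COC(=O)C(C)=C(OC)O[Na] | intermediate (not isolated)
7 | dimethyl 2-methyl-2-(3-methylbut-2-en-1-yl)propanedioate | COC(=O)C(C)(CC=C(C)C)C(=O)OC | intermediate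
8 | (R)-2-(methoxycarbonyl)-2,5-dimethylhex-4-enoic acid | COC(=O)[C@](C)(CC=C(C)C)C(=O)O | intermediate
9 | (R)-2-methylbutanoic acid | CC[C@@H](C)C(=O)O | starting material
10 | tert-butyl acetoacetate | CC(=O)CC(=O)OC(C)(C)C | starting material
11 | (R)-2-methylbutanoyl chloride | CC[C@@H](C)C(=O)Cl | intermediate (not isolated)
12 | tert-butyl (4R)-2-acetyl-4-methyl-3-oxohexanoate (C2 labile, enolised) | CC[C@@H](C)C(=O)C(C(C)=O)C(=O)OC(C)(C)C | intermediate
13 | (R)-5-methylheptane-2,4-dione | CC[C@@H](C)C(=O)CC(C)=O | intermediate
14 | methyl (S)-2-(chlorocarbonyl)-2,5-dimethylhex-4-enoate (same spatial arrangement as 8; the descriptor changes because COCl outranks CO2Me) | COC(=O)[C@](C)(CC=C(C)C)C(=O)Cl | intermediate (not isolated)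
15 | dilithium (R)-5-methylhepta-1,3-diene-2,4-diolate | C=C(O[Li])C=C(O[Li])[C@H](C)CC | intermediate (not isolated)
16 | methyl (2R,8R)-2,8-dimethyl-2-(3-methylbut-2-en-1-yl)-3,5,7-trioxodecanoate | COC(=O)[C@](C)(CC=C(C)C)C(=O)CC(=O)CC(=O)[C@H](C)CC | intermediate
17 | (6R)-3,5-dihydroxy-6-methyl-6-(3-methylbut-2-en-1-yl)-2-[(2R)-2-methylbutanoyl]cyclohexa-2,4-dien-1-one | C1=C(O)[C@@](C)(CC=C(C)C)C(=O)C(C(=O)[C@H](C)CC)=C1O | intermediate
18 | (6R)-3,5-dihydroxy-6-methyl-6-(3-methylbut-2-en-1-yl)-2-[(2R)-2-methylbutanoyl]-4-(morpholin-4-ylmethyl)cyclohexa-2,4-dien-1-one | C1COCCN1CC1=C(O)[C@@](C)(CC=C(C)C)C(=O)C(C(=O)[C@H](C)CC)=C1O | intermediate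
19 | (2R)-5-hydroxy-2-methyl-2-(3-methylbut-2-en-1-yl)-4-[(2R)-2-methylbutanoyl]-6-methylidenecyclohex-4-ene-1,3-dione | C=C1C(=O)[C@@](C)(CC=C(C)C)C(=O)C(C(=O)[C@H](C)CC)=C1O | intermediate (not isolated)
20 | (1S,3aR,5R,9aR)-8-hydroxy-5-methyl-5-(3-methylbut-2-en-1-yl)-7-[(2R)-2-methylbutanoyl]-1-(prop-1-en-2-yl)-3a-[(triethylsilyl)oxy]-1,2,3,3a,9,9a-hexahydrocyclopenta[b]chromen-6(5H)-one | C=C(C)[C@H]1CC[C@@]2(O[Si](CC)(CC)CC)[C@@H]1CC1=C(O2)[C@@](C)(CC=C(C)C)C(=O)C(C(=O)[C@H](C)CC)=C1O | intermediate
21 | (6R)-3,5-dihydroxy-6-methyl-6-(3-methylbut-2-en-1-yl)-2-[(2R)-2-methylbutanoyl]-4-{[(1R,5S)-2-oxo-5-(prop-1-en-2-yl)cyclopentyl]methyl}cyclohexa-2,4-dien-1-one | C=C(C)[C@H]1CCC(=O)[C@@H]1CC1=C(O)[C@@](C)(CC=C(C)C)C(=O)C(C(=O)[C@H](C)CC)=C1O | intermediate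
22 | (6R)-3,5-dihydroxy-4-{[(1R,2S,5S)-2-hydroxy-2-methyl-5-(prop-1-en-2-yl)cyclopentyl]methyl}-6-methyl-6-(3-methylbut-2-en-1-yl)-2-[(2R)-2-methylbutanoyl]cyclohexa-2,4-dien-1-one | C=C(C)[C@H]1CC[C@](C)(O)[C@@H]1CC1=C(O)[C@@](C)(CC=C(C)C)C(=O)C(C(=O)[C@H](C)CC)=C1O | target

Total step count: 11.
Longest linear sequence: 8 steps. This is steps 2, 3, 6, 7, 8, 9, 10, 11 from 5, and equally steps 4 to 11 from 9.

Steps most likely to fail

1. Step 9.
- **Risk:** The silyl group of the enol ether may be lost by proton or silyl transfer to the acidic, amine-releasing partner. The transient heterodiene may also self-condense. Either process may outrun the cycloaddition.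
- **Fallback:** The polarity is reversed, with ring A as the Michael donor. The fallback sets out from 4 and 17 and comes back to the route at 21. Compound 4 is aminomethylated with dimethylmethylideneammonium iodide in CH2Cl2, anti to the isopropenyl group, to give (2S,3S)-2-[(dimethylamino)methyl]-3-(prop-1-en-2-yl)cyclopentan-1-one F1. Methyl iodide in Et2O converts it into {[(1S,5S)-2-oxo-5-(prop-1-en-2-yl)cyclopentyl]methyl}trimethylammonium iodide F2. Two-phase aq NaHCO3/CH2Cl2 eliminates the amine to give (R)-2-methylidene-3-(prop-1-en-2-yl)cyclopentan-1-one F3. Conjugate addition of 17 through C1 (catalytic Et3N, THF, 0 °C → rt) to F3, with thermodynamic protonation at C1', should give the trans ketone 21.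

2. Step 6.
- **Risk:** Slow attack at the hindered acyl carbon, O-acylation of the dianion or premature proton transfer may consume the partners. Any attack at the ester carbonyl would erode the configuration at C3.
- **Fallback:** Aldol addition and oxidation replace the acylation. The fallback sets out from 14 and 15 and comes back at 16. Compound 14 is reduced with LiAlH(OtBu)3 in THF at −78 °C to methyl (R)-2-formyl-2,5-dimethylhex-4-enoate F4. The aldehyde is far more electrophilic than the ester. Dianion 15 adds through its terminal carbon at −78 °C to give methyl (2R,8R)-3-hydroxy-2,8-dimethyl-2-(3-methylbut-2-en-1-yl)-5,7-dioxodecanoate F5 as a mixture of carbinol epimers. Dess–Martin periodinane in CH2Cl2 oxidises this mixture to 16.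

3. Step 3.
- **Risk:** The enzyme may select insufficiently, or in the reverse sense, between the two enantiotopic ester groups. The prenyl group lies near the size at which the enzyme's preference changes over.
- **Fallback:** Reductive desymmetrisation with a small-molecule catalyst, both antipodes of which can be made. The fallback sets out from 7 and comes back at 8. One ester group is hydrosilylated with HSi(OMe)3 under a dinuclear zinc catalyst formed from ZnEt2 and a chiral tetradentate aminophenol ligand. Desilylation with K2CO3/MeOH gives methyl (R)-2-(hydroxymethyl)-2,5-dimethylhex-4-enoate F6. TEMPO (cat.)/PhI(OAc)2 in MeCN–H2O oxidises the primary alcohol to the acid 8.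

Further compounds
F1 | step 9 | (2S,3S)-2-[(dimethylamino)methyl]-3-(prop-1-en-2-yl)cyclopentan-1-one | C=C(C)[C@H]1CCC(=O)[C@@H]1CN(C)C
F2 | step 9 | {[(1S,5S)-2-oxo-5-(prop-1-en-2-yl)cyclopentyl]methyl}trimethylammonium iodide | C=C(C)[C@H]1CCC(=O)[C@@H]1C[N+](C)(C)C.[I-]
F3 | step 9 | (R)-2-methylidene-3-(prop-1-en-2-yl)cyclopentan-1-one | C=C(C)[C@H]1CCC(=O)C1=C
F4 | step 6 | methyl (R)-2-formyl-2,5-dimethylhex-4-enoate | COC(=O)[C@](C)(CC=C(C)C)C=O
F5 | step 6 | methyl (2R,8R)-3-hydroxy-2,8-dimethyl-2-(3-methylbut-2-en-1-yl)-5,7-dioxodecanoate (both carbinol epimers) | COC(=O)[C@](C)(CC=C(C)C)C(O)CC(=O)CC(=O)[C@H](C)CC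
F6 | step 3 | methyl (R)-2-(hydroxymethyl)-2,5-dimethylhex-4-enoate | COC(=O)[C@](C)(CC=C(C)C)CO
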